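**Retrosynthetic overview**

1. The plan rests on ring A being a hexasubstituted phloroglucinol (C1 chiral C10 chain, C2 OH, C3 aroyl, C4 OH, C5 prenyl, C6 OMe) whose array C6–C1–C1′H2–C2′(H)(isopropenyl)–CH2CH2–C(Me)=CH2 is the opened C1=C2 ring alkene of (R)-limonene, lengthened by one carbon to an ynol ether.
2. Target ⇒ allyl removal, C6 O-methylation and desilylation ⇒ C3 aroylation of a ring-A phenol bearing C3–H (C3 bromide, aryllithium, protected 3-hydroxybenzaldehyde, oxidation).
3. Ring A ⇒ chiral siloxyalkyne (supplies C1, C6 and the side chain) + 2-prenyl-3-siloxycyclobutenone (supplies C2–C5): a vinylketene–alkyne [2+2] makes C1–C2 and C5–C6, and a 6π electrocyclization makes C2–C3.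
4. Siloxyalkyne ⇒ (R)-limonene (epoxidation, periodate cleavage, alkynylation, methylenation, alkyne oxidation/O-silylation); cyclobutenone ⇒ 4-methylpent-3-enoic acid (ester, ynolate homologation/O-silylation, ketene [2+2]).
5. Ring order: ring B is bought as 3-hydroxybenzaldehyde; ring A is the only ring constructed, in step 9.

Key step: step 9

Remark: the (R) descriptor of C2′ in the target equals that of C4 of (R)-limonene (CIP order isopropenyl > CH2–aryl or CH2–alkynyl > CH2CH2 throughout), so the centre is carried through unchanged. Ketene gas from a laboratory generator is treated as a reagent.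

**Route**

Step 1
Reactants: 1 (R)-limonene
Product: 2 (4R)-limonene 1,2-oxide (cis/trans mixture)
Conditions: mCPBA, CH2Cl2, 0 °C
Reagents that add atoms: mCPBA, O=C(OO)c1cccc(Cl)c1
Why: Prilezhaev epoxidation should select the more electron-rich trisubstituted ring alkene over the isopropenyl group; the epoxide diastereomers do not matter because both new centres are destroyed in step 2, and C4 is untouched.

Step 2
Reactants: 2 (4R)-limonene 1,2-oxide
Product: 4 (3R)-6-oxo-3-(prop-1-en-2-yl)heptanal, via diol 3 (not isolated)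
Conditions: H5IO6, THF/H2O, 0 °C → rt
Reagents that add atoms: water, O
Why: Acid-mediated epoxide hydrolysis to diol 3 followed by Malaprade glycol cleavage should open the ring between the former C1 and C2 to the methyl ketone and the aldehyde, and the stereocentre, now β to the aldehyde, cannot epimerise.

Step 3
Reactants: 4 (3R)-6-oxo-3-(prop-1-en-2-yl)heptanal
Product: 5 (5R)-5-(prop-1-en-2-yl)oct-7-yn-2-one
Conditions: MeC(O)C(N2)P(O)(OMe)2, K2CO3, MeOH, 0 °C → rt
Reagents that add atoms: dimethyl (1-diazo-2-oxopropyl)phosphonate, CC(=O)C(=[N+]=[N-])P(=O)(OC)OC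
Why: Seyferth–Gilbert homologation with the Ohira–Bestmann reagent under mild carbonate conditions should convert the aldehyde, which reacts much faster than the methyl ketone and faster than it enolises, into the terminal alkyne with one added carbon.

Step 4
Reactants: 5 (5R)-5-(prop-1-en-2-yl)oct-7-yn-2-one
Product: 6 (4R)-7-methyl-4-(prop-1-en-2-yl)oct-7-en-1-yne
Conditions: Ph3PCH3Br, KOt-Bu, THF, 0 °C → rt
Reagents that add atoms: methyltriphenylphosphonium bromide, C[P+](c1ccccc1)(c1ccccc1)c1ccccc1.[Br-]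
Why: Wittig methylenation of the methyl ketone should install the 1,1-disubstituted alkene, since the ylide is too weak a base to be consumed by the terminal alkyne and the stereocentre is remote from the carbonyl.

Step 5
Reactants: 6 (4R)-7-methyl-4-(prop-1-en-2-yl)oct-7-en-1-yne
Product: 8 (4R)-7-methyl-4-(prop-1-en-2-yl)-1-(triisopropylsilyloxy)oct-7-en-1-yne, via lithium ynolate 7 (not isolated)
Conditions: n-BuLi, THF, −78 °C; LiOOt-Bu (from t-BuOOH and LiN(SiMe3)2), −78 → 0 °C; TIPSOTf, −78 °C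
Reagents that add atoms: tert-butyl hydroperoxide, CC(C)(C)OO; triisopropylsilyl triflate, CC(C)[Si](OS(=O)(=O)C(F)(F)F)(C(C)C)C(C)C
Why: After deprotonation of the alkyne C–H, electrophilic oxygen transfer from lithium tert-butyl peroxide (Julia-type acetylide oxidation) should give ynolate 7, which the bulky silyl triflate traps on oxygen, while the unactivated alkenes are inert to the peroxide anion.

Step 6
Reactants: 9 4-methylpent-3-enoic acid
Product: 10 methyl 4-methylpent-3-enoate
Conditions: MeI, K2CO3, DMF, rt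
Reagents that add atoms: iodomethane, CI
Why: SN2 O-alkylation of the carboxylate should give the methyl ester under conditions too mild to move the β,γ-alkene into conjugation.

Step 7
Reactants: 10 methyl 4-methylpent-3-enoate
Product: 12 5-methyl-1-(triisopropylsilyloxy)hex-4-en-1-yne, via lithium ynolate 11 (not isolated)
Conditions: LiCHBr2 (from CH2Br2 and LiTMP, lithium 2,2,6,6-tetramethylpiperidide), THF, −78 °C; LiN(SiMe3)2, −78 → −20 °C; n-BuLi, −78 °C → rt; TIPSCl, −78 °C → rt
Reagents that add atoms: dibromomethane, BrCBr; triisopropylsilyl chloride, CC(C)[Si](Cl)(C(C)C)C(C)C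
Why: In the Kowalski ester homologation LiCHBr2 adds to the ester carbonyl, and base-induced collapse, bromine–lithium exchange and 1,2-shift of the prenyl group should deliver ynolate 11, which the bulky silyl chloride captures on oxygen.

Step 8
Reactants: 12 5-methyl-1-(triisopropylsilyloxy)hex-4-en-1-yne
Product: 13 2-(3-methylbut-2-enyl)-3-(triisopropylsilyloxy)cyclobut-2-en-1-one
Conditions: ketene (gas), CH2Cl2, 0 °C → rt
Reagents that add atoms: ketene, C=C=O
Why: The [2+2] cycloaddition of ketene with the electron-rich siloxyalkyne should join the ketene carbonyl carbon to the alkyne carbon remote from oxygen and so give the 2-alkyl-3-silyloxycyclobutenone as a single regioisomer, well below the temperature at which it ring-opens.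

Step 9
Reactants: 8 (4R)-7-methyl-4-(prop-1-en-2-yl)-1-(triisopropylsilyloxy)oct-7-en-1-yne; 13 2-(3-methylbut-2-enyl)-3-(triisopropylsilyloxy)cyclobut-2-en-1-one
Product: 18 ring-A phenol 2-[(2R)-5-methyl-2-(prop-1-en-2-yl)hex-5-enyl]-4-(3-methylbut-2-enyl)-3,5-bis(triisopropylsilyloxy)phenol (C2–OH free; C4 and C6 OTIPS; C3–H), via vinylketene 14 (not isolated), via vinylcyclobutenone 15 (not isolated), via dienylketene 16 (not isolated), via cyclohexadienone 17 (not isolated)
Conditions: toluene, 90 → 110 °C, 13 added slowly to 8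
Reagents that add atoms: none
Why: Heating should open 13 by 4π electrocyclic ring opening to the (1-silyloxyvinyl)ketene 14; the nucleophilic, oxygen-remote carbon of ynol ether 8 attacks the ketene carbonyl carbon and the [2+2] cycloaddition gives vinylcyclobutenone 15 (bonds C1–C2 and C5–C6), which opens again (4π) to dienylketene 16. Ring A then closes by a thermal disrotatory 6π electrocyclization between the ketene carbon (C2) and the terminal methylene (C3) to cyclohexadienone 17, and tautomerisation gives phenol 18. This is the cyclobutenone/siloxyalkyne (Danheiser-type) benzannulation, the established route from vinylketenes and silyl ynol ethers to resorcinol silyl ethers, used here with a 3-silyloxycyclobutenone so that the three oxygens of the phloroglucinol arrive differentiated. No stereocentre is created (the quaternary carbon of 15 disappears on ring opening), and the limonene-derived centre, two atoms from the reacting alkyne, is not touched under neutral thermal conditions. The step needs regiocontrol, which the polarity of the ynol ether secures: the chiral chain can only end up ortho to the free hydroxyl, the alkyne oxygen between the two alkyl groups and the single ring CH (C3) between the hydroxyl and the C4 silyl ether, while the prenyl and 1,1-disubstituted alkenes are far less reactive toward ketenes than the electron-rich alkyne.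

Step 10
Reactants: 18 ring-A phenol
Product: 19 6-bromo-2-[(2R)-5-methyl-2-(prop-1-en-2-yl)hex-5-enyl]-4-(3-methylbut-2-enyl)-3,5-bis(triisopropylsilyloxy)phenol (C3 bromide)
Conditions: NBS, CH2Cl2, −78 → 0 °C
Reagents that add atoms: N-bromosuccinimide, O=C1CCC(=O)N1Br
Why: Electrophilic aromatic bromination should occur at C3, the only free ring position, which is activated by the ortho hydroxyl and the ortho and para silyloxy groups and therefore reacts far faster than the alkenes at low temperature.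

Step 11
Reactants: 19 C3 bromophenol
Product: 20 1-(allyloxy)-2-bromo-4-(3-methylbut-2-enyl)-6-[(2R)-5-methyl-2-(prop-1-en-2-yl)hex-5-enyl]-3,5-bis(triisopropylsilyloxy)benzene (C2 O-allyl)
Conditions: allyl bromide, K2CO3, DMF, rt
Reagents that add atoms: allyl bromide, C=CCBr
Why: Williamson O-allylation of the phenoxide should mask the acidic C2 hydroxyl before metalation, and the doubly ortho-flanked aryl TIPS ethers tolerate K2CO3 in DMF.

Step 12
Reactants: 21 3-hydroxybenzaldehyde
Product: 22 3-(allyloxy)benzaldehyde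
Conditions: allyl bromide, K2CO3, DMF, rt
Reagents that add atoms: allyl bromide, C=CCBr
Why: Williamson etherification should protect the ring-B phenol as an allyl ether that survives organolithium addition, oxidation, fluoride and carbonate base and is later removed under neutral palladium catalysis.

Step 13
Reactants: 20 C2 O-allyl aryl bromide; 22 3-(allyloxy)benzaldehyde
Product: 24 [3-(allyloxy)phenyl]{2-(allyloxy)-3-[(2R)-5-methyl-2-(prop-1-en-2-yl)hex-5-enyl]-5-(3-methylbut-2-enyl)-4,6-bis(triisopropylsilyloxy)phenyl}methanol (both carbinol epimers), via aryllithium 23 (not isolated)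
Conditions: n-BuLi, THF, −78 °C; then 22, −78 °C; then H2O
Reagents that add atoms: none
Why: Bromine–lithium exchange at −78 °C should give aryllithium 23, stabilised by its two ortho oxygens, which undergoes 1,2-addition to the aldehyde faster than O-to-C silyl migration at this temperature; the carbinol centre forms without control and is removed in step 14.

Step 14
Reactants: 24 diaryl carbinol
Product: 25 [3-(allyloxy)phenyl]{2-(allyloxy)-3-[(2R)-5-methyl-2-(prop-1-en-2-yl)hex-5-enyl]-5-(3-methylbut-2-enyl)-4,6-bis(triisopropylsilyloxy)phenyl}methanone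
Conditions: Dess–Martin periodinane, CH2Cl2, rt
Reagents that add atoms: none
Why: Dess–Martin oxidation of the hindered diaryl carbinol should give the benzophenone under neutral conditions that leave alkenes, allyl ethers and silyl ethers alone, no free phenol being present.

Step 15
Reactants: 25 bis-silyl benzophenone
Product: 26 {2-(allyloxy)-4,6-dihydroxy-3-[(2R)-5-methyl-2-(prop-1-en-2-yl)hex-5-enyl]-5-(3-methylbut-2-enyl)phenyl}[3-(allyloxy)phenyl]methanone (C4 and C6 OH free)
Conditions: Bu4NF, AcOH, THF, 0 °C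
Reagents that add atoms: none
Why: Fluoride-induced Si–O cleavage should remove both aryl TIPS ethers, the acetic acid buffer keeps the electron-rich phenoxides protonated, and allyl ethers and alkenes are inert.

Step 16
Reactants: 26 C4/C6 diphenol
Product: 27 {2-(allyloxy)-6-hydroxy-4-methoxy-3-[(2R)-5-methyl-2-(prop-1-en-2-yl)hex-5-enyl]-5-(3-methylbut-2-enyl)phenyl}[3-(allyloxy)phenyl]methanone (C6 OMe)
Conditions: MeI, K2CO3, acetone, rt
Reagents that add atoms: iodomethane, CI
Why: Williamson O-methylation should select the C6 hydroxyl, which is para to the ketone, more acidic and not hydrogen-bonded, whereas the C4 hydroxyl is held in a chelate with the carbonyl.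

Step 17
Reactants: 27 bis-allyl ether
Product: 28 {2,6-dihydroxy-4-methoxy-3-[(2R)-5-methyl-2-(prop-1-en-2-yl)hex-5-enyl]-5-(3-methylbut-2-enyl)phenyl}(3-hydroxyphenyl)methanone (target)
Conditions: Pd(PPh3)4 (cat.), morpholine, THF, rt
Reagents that add atoms: none
Why: In this Tsuji–Trost deallylation zerovalent palladium should ionise both aryl allyl ethers to π-allyl complexes that morpholine captures, freeing the C2 and ring-B phenols under neutral conditions that spare the prenyl group, the 1,1-disubstituted alkenes and the stereocentre.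

**Compound list**

1 | (R)-limonene | CC1=CC[C@@H](CC1)C(C)=C | starting material
2 | (4R)-limonene 1,2-oxide (cis/trans mixture) | CC12OC1C[C@@H](CC2)C(C)=C | intermediate
3 | (4R)-p-menth-8-ene-1,2-diol | CC1(O)C(O)C[C@@H](CC1)C(C)=C | intermediate (not isolated)
4 | (3R)-6-oxo-3-(prop-1-en-2-yl)heptanal | CC(=O)CC[C@H](CC=O)C(C)=C | intermediate
5 | (5R)-5-(prop-1-en-2-yl)oct-7-yn-2-one | CC(=O)CC[C@H](CC#C)C(C)=C | intermediate
6 | (4R)-7-methyl-4-(prop-1-en-2-yl)oct-7-en-1-yne | C=C(C)CC[C@H](CC#C)C(=C)C | intermediate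
7 | lithium (4R)-7-methyl-4-(prop-1-en-2-yl)oct-7-en-1-yn-1-olate | C=C(C)CC[C@H](CC#C[O-])C(=C)C.[Li+] | intermediate (not isolated)
8 | (4R)-7-methyl-4-(prop-1-en-2-yl)-1-(triisopropylsilyloxy)oct-7-en-1-yne | C=C(C)CC[C@H](CC#CO[Si](C(C)C)(C(C)C)C(C)C)C(=C)C | intermediate
9 | 4-methylpent-3-enoic acid | CC(C)=CCC(=O)O | starting material
10 | methyl 4-methylpent-3-enoate | COC(=O)CC=C(C)C | intermediate
11 | lithium 5-methylhex-4-en-1-yn-1-olate | CC(C)=CCC#C[O-].[Li+] | intermediate (not isolated)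
12 | 5-methyl-1-(triisopropylsilyloxy)hex-4-en-1-yne | CC(C)=CCC#CO[Si](C(C)C)(C(C)C)C(C)C | intermediate
13 | 2-(3-methylbut-2-enyl)-3-(triisopropylsilyloxy)cyclobut-2-en-1-one | O=C1CC(O[Si](C(C)C)(C(C)C)C(C)C)=C1CC=C(C)C | intermediate
14 | 2-(3-methylbut-2-enyl)-3-(triisopropylsilyloxy)buta-1,3-dien-1-one (vinylketene) | O=C=C(CC=C(C)C)C(=C)O[Si](C(C)C)(C(C)C)C(C)C | intermediate (not isolated)
15 | 4-(3-methylbut-2-enyl)-2-[(2R)-5-methyl-2-(prop-1-en-2-yl)hex-5-enyl]-3-(triisopropylsilyloxy)-4-[1-(triisopropylsilyloxy)vinyl]cyclobut-2-en-1-one (both C4 epimers) | C=C(C)CC[C@H](CC1=C(O[Si](C(C)C)(C(C)C)C(C)C)C(CC=C(C)C)(C(=C)O[Si](C(C)C)(C(C)C)C(C)C)C1=O)C(=C)C | intermediate (not isolated)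
16 | dienylketene: 4-(3-methylbut-2-enyl)-2-[(2R)-5-methyl-2-(prop-1-en-2-yl)hex-5-enyl]-3,5-bis(triisopropylsilyloxy)hexa-1,3,5-trien-1-one | C=C(C)CC[C@H](CC(=C=O)C(O[Si](C(C)C)(C(C)C)C(C)C)=C(CC=C(C)C)C(=C)O[Si](C(C)C)(C(C)C)C(C)C)C(=C)C | intermediate (not isolated)
17 | 4-(3-methylbut-2-enyl)-2-[(2R)-5-methyl-2-(prop-1-en-2-yl)hex-5-enyl]-3,5-bis(triisopropylsilyloxy)cyclohexa-2,4-dien-1-one | C=C(C)CC[C@H](CC1=C(O[Si](C(C)C)(C(C)C)C(C)C)C(CC=C(C)C)=C(O[Si](C(C)C)(C(C)C)C(C)C)CC1=O)C(=C)C | intermediate (not isolated)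
18 | 2-[(2R)-5-methyl-2-(prop-1-en-2-yl)hex-5-enyl]-4-(3-methylbut-2-enyl)-3,5-bis(triisopropylsilyloxy)phenol | C=C(C)CC[C@H](Cc1c(O)cc(O[Si](C(C)C)(C(C)C)C(C)C)c(CC=C(C)C)c1O[Si](C(C)C)(C(C)C)C(C)C)C(=C)C | intermediate
19 | 6-bromo-2-[(2R)-5-methyl-2-(prop-1-en-2-yl)hex-5-enyl]-4-(3-methylbut-2-enyl)-3,5-bis(triisopropylsilyloxy)phenol | C=C(C)CC[C@H](Cc1c(O)c(Br)c(O[Si](C(C)C)(C(C)C)C(C)C)c(CC=C(C)C)c1O[Si](C(C)C)(C(C)C)C(C)C)C(=C)C | intermediate
20 | 1-(allyloxy)-2-bromo-4-(3-methylbut-2-enyl)-6-[(2R)-5-methyl-2-(prop-1-en-2-yl)hex-5-enyl]-3,5-bis(triisopropylsilyloxy)benzene | C=C(C)CC[C@H](Cc1c(OCC=C)c(Br)c(O[Si](C(C)C)(C(C)C)C(C)C)c(CC=C(C)C)c1O[Si](C(C)C)(C(C)C)C(C)C)C(=C)C | intermediate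
21 | 3-hydroxybenzaldehyde | O=Cc1cccc(O)c1 | starting material
22 | 3-(allyloxy)benzaldehyde | O=Cc1cccc(OCC=C)c1 | intermediate
23 | aryllithium from 20 (Li at C3) | C=C(C)CC[C@H](Cc1c(OCC=C)c([Li])c(O[Si](C(C)C)(C(C)C)C(C)C)c(CC=C(C)C)c1O[Si](C(C)C)(C(C)C)C(C)C)C(=C)C | intermediate (not isolated)
24 | [3-(allyloxy)phenyl]{2-(allyloxy)-3-[(2R)-5-methyl-2-(prop-1-en-2-yl)hex-5-enyl]-5-(3-methylbut-2-enyl)-4,6-bis(triisopropylsilyloxy)phenyl}methanol (both carbinol epimers) | C=C(C)CC[C@H](Cc1c(OCC=C)c(C(O)c2cccc(OCC=C)c2)c(O[Si](C(C)C)(C(C)C)C(C)C)c(CC=C(C)C)c1O[Si](C(C)C)(C(C)C)C(C)C)C(=C)C | intermediate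
25 | [3-(allyloxy)phenyl]{2-(allyloxy)-3-[(2R)-5-methyl-2-(prop-1-en-2-yl)hex-5-enyl]-5-(3-methylbut-2-enyl)-4,6-bis(triisopropylsilyloxy)phenyl}methanone | C=C(C)CC[C@H](Cc1c(OCC=C)c(C(=O)c2cccc(OCC=C)c2)c(O[Si](C(C)C)(C(C)C)C(C)C)c(CC=C(C)C)c1O[Si](C(C)C)(C(C)C)C(C)C)C(=C)C | intermediate
26 | {2-(allyloxy)-4,6-dihydroxy-3-[(2R)-5-methyl-2-(prop-1-en-2-yl)hex-5-enyl]-5-(3-methylbut-2-enyl)phenyl}[3-(allyloxy)phenyl]methanone | C=C(C)CC[C@H](Cc1c(OCC=C)c(C(=O)c2cccc(OCC=C)c2)c(O)c(CC=C(C)C)c1O)C(=C)C | intermediate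
27 | {2-(allyloxy)-6-hydroxy-4-methoxy-3-[(2R)-5-methyl-2-(prop-1-en-2-yl)hex-5-enyl]-5-(3-methylbut-2-enyl)phenyl}[3-(allyloxy)phenyl]methanone | C=C(C)CC[C@H](Cc1c(OCC=C)c(C(=O)c2cccc(OCC=C)c2)c(O)c(CC=C(C)C)c1OC)C(=C)C | intermediate
28 | {2,6-dihydroxy-4-methoxy-3-[(2R)-5-methyl-2-(prop-1-en-2-yl)hex-5-enyl]-5-(3-methylbut-2-enyl)phenyl}(3-hydroxyphenyl)methanone | C=C(C)CC[C@H](Cc1c(O)c(C(=O)c2cccc(O)c2)c(O)c(CC=C(C)C)c1OC)C(=C)C | target

**Step count and risk**

Total steps: 17. Longest linear sequence: 13 (steps 1–5, 9–11, 13–17).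

Steps most likely to fail:

1. Step 9. The vinylketene may be lost to dimerisation, or to acylation of the phenol already formed, before the bimolecular [2+2] with the β-branched alkyne, which is too valuable to use in large excess. The fallback exchanges the roles of the two fragments; it sets out from 8 and 12 and comes back to the route at 28. Alkyne 8 is treated with ketene as in step 8 to give 2-[(2R)-5-methyl-2-(prop-1-en-2-yl)hex-5-enyl]-3-(triisopropylsilyloxy)cyclobut-2-en-1-one F1. Heating F1 in toluene with an excess of the cheap alkyne 12 should give the isomeric phenol F2, in which the C4 hydroxyl is free and C2 and C6 carry the silyl ethers. Because C2 and C4 both end as free hydroxyls, F2 can follow the same operations as 18: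
   - NBS should give the C3 bromophenol F3.
   - Allyl bromide and K2CO3 should give the C4 allyl ether F4.
   - n-BuLi followed by 22 should give the carbinol F5.
   - Dess–Martin periodinane should give the ketone F6.
   - Bu4NF/AcOH should give the C2/C6 diphenol F7.
   - MeI and K2CO3 should methylate the unchelated C6 hydroxyl to give the methyl ether F8.
   - Pd(PPh3)4 and morpholine should then release 28.

2. Step 7. LiCHBr2 or residual amide base may deprotonate the doubly activated α-CH2 of the β,γ-unsaturated ester instead of adding to the carbonyl, or the carbenoid rearrangement may stall. The fallback reaches the same ynolate by acetylide oxidation; it sets out from 10 and comes back at ynolate 11 and hence 12. Ester 10 is reduced with i-Bu2AlH (CH2Cl2, −78 °C) to 4-methylpent-3-enal F9. Corey–Fuchs olefination (CBr4, PPh3, CH2Cl2, 0 °C) should give 1,1-dibromo-5-methylhexa-1,4-diene F10. n-BuLi (2 equiv, THF, −78 °C) should convert F10 into lithium 5-methylhex-4-en-1-yn-1-ide F11, which is oxidised in the same flask with LiOOt-Bu to ynolate 11 and silylated with TIPSOTf as in step 5 to give 12.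

3. Step 13. Addition of the aryllithium, flanked by the allyloxy group and the bulky silyloxy group, to the aldehyde may be slow enough for protonation or O-to-C migration of the neighbouring silyl group to take over. The fallback delivers the acyl group intramolecularly; it sets out from 19 and 22 and comes back at 25, bypassing steps 11, 13 and 14. Aldehyde 22 is oxidised (NaClO2, NaH2PO4, 2-methylbut-2-ene, t-BuOH/H2O) to 3-(allyloxy)benzoic acid F12. Steglich esterification of bromophenol 19 with F12 (DCC, DMAP, CH2Cl2) should give the aryl ester F13. t-BuLi (THF, −90 °C) should trigger bromine–lithium exchange and an anionic Fries 1,3 O-to-C acyl shift to the o-hydroxybenzophenone F14. O-allylation of F14 (allyl bromide, K2CO3, DMF) should give 25.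

**Further compounds**

F1 | step 9 | 2-[(2R)-5-methyl-2-(prop-1-en-2-yl)hex-5-enyl]-3-(triisopropylsilyloxy)cyclobut-2-en-1-one | C=C(C)CC[C@H](CC1=C(O[Si](C(C)C)(C(C)C)C(C)C)CC1=O)C(=C)C
F2 | step 9 | 4-[(2R)-5-methyl-2-(prop-1-en-2-yl)hex-5-enyl]-2-(3-methylbut-2-enyl)-3,5-bis(triisopropylsilyloxy)phenol | C=C(C)CC[C@H](Cc1c(O[Si](C(C)C)(C(C)C)C(C)C)cc(O)c(CC=C(C)C)c1O[Si](C(C)C)(C(C)C)C(C)C)C(=C)C
F3 | step 9 | 6-bromo-4-[(2R)-5-methyl-2-(prop-1-en-2-yl)hex-5-enyl]-2-(3-methylbut-2-enyl)-3,5-bis(triisopropylsilyloxy)phenol | C=C(C)CC[C@H](Cc1c(O[Si](C(C)C)(C(C)C)C(C)C)c(Br)c(O)c(CC=C(C)C)c1O[Si](C(C)C)(C(C)C)C(C)C)C(=C)C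
F4 | step 9 | allyl ether of F3 (C4 O-allyl, C3 Br, C2 and C6 OTIPS) | C=C(C)CC[C@H](Cc1c(O[Si](C(C)C)(C(C)C)C(C)C)c(Br)c(OCC=C)c(CC=C(C)C)c1O[Si](C(C)C)(C(C)C)C(C)C)C(=C)C
F5 | step 9 | [3-(allyloxy)phenyl]{2-(allyloxy)-5-[(2R)-5-methyl-2-(prop-1-en-2-yl)hex-5-enyl]-3-(3-methylbut-2-enyl)-4,6-bis(triisopropylsilyloxy)phenyl}methanol (both carbinol epimers) | C=C(C)CC[C@H](Cc1c(O[Si](C(C)C)(C(C)C)C(C)C)c(C(O)c2cccc(OCC=C)c2)c(OCC=C)c(CC=C(C)C)c1O[Si](C(C)C)(C(C)C)C(C)C)C(=C)C
F6 | step 9 | [3-(allyloxy)phenyl]{2-(allyloxy)-5-[(2R)-5-methyl-2-(prop-1-en-2-yl)hex-5-enyl]-3-(3-methylbut-2-enyl)-4,6-bis(triisopropylsilyloxy)phenyl}methanone | C=C(C)CC[C@H](Cc1c(O[Si](C(C)C)(C(C)C)C(C)C)c(C(=O)c2cccc(OCC=C)c2)c(OCC=C)c(CC=C(C)C)c1O[Si](C(C)C)(C(C)C)C(C)C)C(=C)C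
F7 | step 9 | {2-(allyloxy)-4,6-dihydroxy-5-[(2R)-5-methyl-2-(prop-1-en-2-yl)hex-5-enyl]-3-(3-methylbut-2-enyl)phenyl}[3-(allyloxy)phenyl]methanone | C=C(C)CC[C@H](Cc1c(O)c(C(=O)c2cccc(OCC=C)c2)c(OCC=C)c(CC=C(C)C)c1O)C(=C)C
F8 | step 9 | {2-(allyloxy)-6-hydroxy-4-methoxy-5-[(2R)-5-methyl-2-(prop-1-en-2-yl)hex-5-enyl]-3-(3-methylbut-2-enyl)phenyl}[3-(allyloxy)phenyl]methanone | C=C(C)CC[C@H](Cc1c(O)c(C(=O)c2cccc(OCC=C)c2)c(OCC=C)c(CC=C(C)C)c1OC)C(=C)C
F9 | step 7 | 4-methylpent-3-enal | CC(C)=CCC=O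
F10 | step 7 | 1,1-dibromo-5-methylhexa-1,4-diene | CC(C)=CCC=C(Br)Br
F11 | step 7 | lithium 5-methylhex-4-en-1-yn-1-ide | [Li]C#CCC=C(C)C
F12 | step 13 | 3-(allyloxy)benzoic acid | O=C(O)c1cccc(OCC=C)c1
F13 | step 13 | 6-bromo-2-[(2R)-5-methyl-2-(prop-1-en-2-yl)hex-5-enyl]-4-(3-methylbut-2-enyl)-3,5-bis(triisopropylsilyloxy)phenyl 3-(allyloxy)benzoate | C=C(C)CC[C@H](Cc1c(OC(=O)c2cccc(OCC=C)c2)c(Br)c(O[Si](C(C)C)(C(C)C)C(C)C)c(CC=C(C)C)c1O[Si](C(C)C)(C(C)C)C(C)C)C(=C)C
F14 | step 13 | [3-(allyloxy)phenyl]{2-hydroxy-3-[(2R)-5-methyl-2-(prop-1-en-2-yl)hex-5-enyl]-5-(3-methylbut-2-enyl)-4,6-bis(triisopropylsilyloxy)phenyl}methanone | C=C(C)CC[C@H](Cc1c(O)c(C(=O)c2cccc(OCC=C)c2)c(O[Si](C(C)C)(C(C)C)C(C)C)c(CC=C(C)C)c1O[Si](C(C)C)(C(C)C)C(C)C)C(=C)C
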